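**Retrosynthetic overview**

1. Both benzene rings are bought as acetophenones: catechol ketone 1 (becomes unit B, the 8-hydroxychromone half) and resorcinol ketone 2 (becomes unit A, the 7-hydroxychromone half).
2. Key disconnection: the biaryl bond, cut before either pyranone exists. 1 is used in its oxidised, polarity-reversed form, o-quinone 3, whose C6 (nucleophilic in the catechol) is now electrophilic; the nucleophilic C5 of 2 attacks it to give biaryl diketone 4.
3. Both 4-pyranone rings are disconnected together at O1–C2 and C2–C3: the two acetyl groups of 4 plus two molecules of acid chloride 5 give bis(1,3-diketone) 6, which closes to target 7.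
4. Ring order: no carbocycle is built; the biaryl bond is made first, then both pyranone rings close together in the last step.

Assumption: the target has no stereocentre and its biaryl axis carries only two ortho substituents, so it is taken as configurationally labile and the compound is made as the single achiral structure drawn.

**Route**

Step 1
Reactants: 1 1-(2,3-dihydroxyphenyl)ethan-1-one; 2 1-(2,4-dihydroxyphenyl)ethan-1-one (3 equiv)
Product: 4 1-[5-(2-acetyl-3,4-dihydroxyphenyl)-2,4-dihydroxyphenyl]ethan-1-one, via 3-acetyl-1,2-benzoquinone 3 (not isolated)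
Conditions: PhI(OAc)2 (1.0 equiv), CH2Cl2/(CF3)2CHOH (4:1), −30 °C, 10 min, Ar; then 2 (3 equiv), −30 °C → rt, 2 h
Reagents that add atoms: none
Why: Proposed new method: PhI(OAc)2 dehydrogenates the catechol of 1 to acyl-o-quinone 3, in which C6 of the former catechol (para to the 3-oxygen, normally a nucleophilic phenol position) has become the β-carbon of an enone activated by both the ring carbonyl and the acetyl group, so the least hindered activated carbon of 2 (C5, para to 2-OH and ortho to 4-OH) adds there in a hydrogen-bond-promoted Friedel–Crafts-type conjugate addition and tautomerisation restores the catechol, giving the unsymmetrical biaryl with no stereocentre formed; closest known reaction type: regioselective conjugate arylation of 2-acyl-1,4-benzoquinones and of in-situ-generated o-quinones by phenols and other electron-rich arenes (oxidative phenol–arene cross-coupling).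

Step 2
Reactants: 4 1-[5-(2-acetyl-3,4-dihydroxyphenyl)-2,4-dihydroxyphenyl]ethan-1-one; 5 3-phenylpropanoyl chloride (2.1 equiv)
Product: 6 1-[5-[3,4-dihydroxy-2-(3-oxo-5-phenylpentanoyl)phenyl]-2,4-dihydroxyphenyl]-5-phenylpentane-1,3-dione
Conditions: LiN(SiMe3)2 (8.5 equiv), THF, −78 → −10 °C, 2 h, Ar; then 5 (2.1 equiv), −78 °C → rt; 1 M HCl work-up, used crude
Reagents that add atoms: none
Why: Directed Claisen-type C-acylation of a lithium polyanion: the base turns the four phenols into phenoxides and both acetyl groups into enolates, the enolates are much more nucleophilic than the lithium phenoxides and take up 5 at carbon, the two extra equivalents of base hold each new 1,3-diketone as its enolate, and any ortho O-acyl ester formed is funnelled to the same diketone by Baker–Venkataraman acyl shift; no stereocentre is formed.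

Step 3
Reactants: 6 1-[5-[3,4-dihydroxy-2-(3-oxo-5-phenylpentanoyl)phenyl]-2,4-dihydroxyphenyl]-5-phenylpentane-1,3-dione
Product: 7 7-hydroxy-6-[8-hydroxy-4-oxo-2-(2-phenylethyl)-4H-chromen-5-yl]-2-(2-phenylethyl)-4H-chromen-4-one
Conditions: H2SO4 (0.5 vol %), AcOH, 95 °C, 1 h
Reagents that add atoms: none
Why: Acid-catalysed cyclodehydration of o-hydroxyaryl 1,3-diketones (closing stage of the Baker–Venkataraman/Claisen chromone synthesis): each chelated ortho OH adds to the distal ketone and the hemiketal loses water irreversibly to the aromatic 4-pyranone, while other hemiketals reopen, so both rings close to 7; no stereocentre is present.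

**Compound list**

1 | 1-(2,3-dihydroxyphenyl)ethan-1-one (2',3'-dihydroxyacetophenone) | CC(=O)c1cccc(O)c1O | starting material
2 | 1-(2,4-dihydroxyphenyl)ethan-1-one (2',4'-dihydroxyacetophenone) | CC(=O)c1ccc(O)cc1O | starting material
3 | 3-acetylcyclohexa-3,5-diene-1,2-dione (3-acetyl-1,2-benzoquinone) | CC(=O)C1=CC=CC(=O)C1=O | intermediate
4 | 1-[5-(2-acetyl-3,4-dihydroxyphenyl)-2,4-dihydroxyphenyl]ethan-1-one | CC(=O)c1cc(-c2ccc(O)c(O)c2C(C)=O)c(O)cc1O | intermediate
5 | 3-phenylpropanoyl chloride | O=C(Cl)CCc1ccccc1 | starting material
6 | 1-[5-[3,4-dihydroxy-2-(3-oxo-5-phenylpentanoyl)phenyl]-2,4-dihydroxyphenyl]-5-phenylpentane-1,3-dione | O=C(CCc1ccccc1)CC(=O)c1cc(-c2ccc(O)c(O)c2C(=O)CC(=O)CCc2ccccc2)c(O)cc1O | intermediate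
7 | 7-hydroxy-6-[8-hydroxy-4-oxo-2-(2-phenylethyl)-4H-chromen-5-yl]-2-(2-phenylethyl)-4H-chromen-4-one | O=c1cc(CCc2ccccc2)oc2cc(O)c(-c3ccc(O)c4oc(CCc5ccccc5)cc(=O)c34)cc12 | target

**Step count and risks**

Total step count: 3. Longest linear sequence: 3 steps (1 → 4 → 6 → 7).

Most likely to fail, first: step 1. Ketone 2 is a deactivated resorcinol and may be too slow for quinone 3. It may also attack through C3. Biaryl 4 can be re-oxidised by remaining 3 and cyclise to a dibenzofuran. The fallback sets out from 1 and comes back at 4, leaving the unit A acetyl group off during the coupling. 1 is oxidised to 3 as before and trapped at −40 °C with resorcinol (5 equiv), which is far more nucleophilic, to give 1-[6-(2,4-dihydroxyphenyl)-2,3-dihydroxyphenyl]ethan-1-one F1. The missing acetyl group is then introduced by Nencki/Friedel–Crafts acetylation (AcOH, BF3·OEt2, 90 °C). This goes to the one remaining position para to one resorcinol OH and ortho to the other, because the catechol ring is deactivated by its own acetyl group, and it gives 4.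

Second: step 2. The hexalithio polyanion may be poorly soluble, and 5 has α-hydrogens, so it may be lost to ketene formation or to O-acylation. The fallback sets out from 4 and comes back at 6, delivering the acyl groups intramolecularly. 4 is esterified on all four hydroxyls with 5 (4.5 equiv, pyridine, cat. DMAP, 0 °C → rt) to 4-acetyl-6-[2-acetyl-3,4-bis(3-phenylpropanoyloxy)phenyl]-1,3-phenylene bis(3-phenylpropanoate) F2. KOtBu (THF, 0 °C) then effects a double Baker–Venkataraman O→C acyl shift of the two ortho esters. This gives the bis(3-phenylpropanoate) of 6 at its two non-chelated hydroxyls F3. K2CO3 in MeOH at rt removes these two phenolic esters and returns 6.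

Third: step 3. The 4-OH of unit A can form a six-membered hemiketal with the aryl ketone of unit B, which may stall the closure, and hot acid may degrade the tetraphenol. The fallback sets out from 4 and comes back at 7, avoiding the diketone altogether. A Kabbe-type aldol/oxa-Michael condensation of 4 with 3-phenylpropanal (2.5 equiv; iPr2NH, EtOH, 160 °C, sealed tube) gives 7-hydroxy-6-[8-hydroxy-4-oxo-2-(2-phenylethyl)-3,4-dihydro-2H-chromen-5-yl]-2-(2-phenylethyl)-2,3-dihydro-4H-chromen-4-one F4 as a diastereomer mixture. Both of its C2 stereocentres are then erased by dehydrogenation with I2 (0.2 equiv) in DMSO at 120 °C, which gives 7.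

**Further compounds**

F1 | step 1 | 1-[6-(2,4-dihydroxyphenyl)-2,3-dihydroxyphenyl]ethan-1-one | CC(=O)c1c(O)c(O)ccc1-c1ccc(O)cc1O
F2 | step 2 | 4-acetyl-6-[2-acetyl-3,4-bis(3-phenylpropanoyloxy)phenyl]-1,3-phenylene bis(3-phenylpropanoate) (tetraester of 4) | CC(=O)c1cc(-c2ccc(OC(=O)CCc3ccccc3)c(OC(=O)CCc3ccccc3)c2C(C)=O)c(OC(=O)CCc2ccccc2)cc1OC(=O)CCc1ccccc1
F3 | step 2 | bis(3-phenylpropanoate) of 6 at the two non-chelated hydroxyls (unit A 4-OH, unit B 3-OH, acetophenone numbering) | O=C(CCc1ccccc1)CC(=O)c1cc(-c2ccc(OC(=O)CCc3ccccc3)c(O)c2C(=O)CC(=O)CCc2ccccc2)c(OC(=O)CCc2ccccc2)cc1O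
F4 | step 3 | 7-hydroxy-6-[8-hydroxy-4-oxo-2-(2-phenylethyl)-3,4-dihydro-2H-chromen-5-yl]-2-(2-phenylethyl)-2,3-dihydro-4H-chromen-4-one (mixture of diastereomers, C2 centres unassigned) | O=C1CC(CCc2ccccc2)Oc2cc(O)c(-c3ccc(O)c4OC(CCc5ccccc5)CC(=O)c34)cc21
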